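**Plan**
Numbering: pyrrolidine N4/C3/C2/C1/C9a; azepane N4/C5–C9/C9a; C10 carries Et; lactone B = O–C11–C12–C13(Me)–C14(=O); lactone A = O–C18–C19–C20(Me)–C21(=O).
Cuts: N4–C5 (reductive amination), C7=C8 (Wittig), C13–Me (enolate alkylation), C9–C9a (Mukaiyama–Mannich), C10–Et (cuprate), C10–C11 (alkynylation), C18–C19 (alkylidene-carbene C–H insertion; C19 comes from TMSCHN2).
Enabling feature: in ring A the ring oxygen links C18 to C21. In the acetonyl ether C18H2–O–C21H2–C20(=O)–CH3, a carbene carbon placed on C20 therefore lies exactly 1,5 to the oxygen-activated C18–H bonds, and C18 is the carboxyl carbon of pyroglutamic acid itself.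
Ring order: pyrrolidine (chiral pool), then ring A as a 2,5-dihydrofuran (step 5), then a temporary γ-lactone O11–C8(=O) as template. Ring B follows by hand-over of O11 (step 11), then the C21 carbonyl, and the azepane is closed last.
Stereochemistry: C3 comes from L-pyroglutamate, C18 from C3-controlled insertion, and C11 from catalytic asymmetric alkynylation. C10 and C9 arise by trans,trans relay on the temporary lactone, and C9a by attack anti to the C3 group. C13 is set by alkylation anti to C11, and C20 by hydrogenation anti to the C18 substituent.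

Key step: step 5

Assumption: (S)-BINOL/Ti is taken to deliver the alkynylzinc to the Si face of aldehyde 11 (giving 4R), as in related organozinc additions; (R)-BINOL is used if the sense is opposite.
Remark: the methoxy-bearing carbon (future C9a) in 2–10 is carried as an epimer mixture, because both epimers give the same iminium ion 17.

Step 1
Reactants: 1 methyl (2S)-1-Boc-5-oxopyrrolidine-2-carboxylate
Product: 3 methyl (2S)-1-Boc-5-methoxypyrrolidine-2-carboxylate, via hemiaminal 2 (not isolated)
Conditions: LiEt3BH, THF, −78 °C; then MeOH, p-TsOH (cat.), rt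
Reagents that add atoms: methanol (CO)
Why: Chemoselective hydride addition to the imide-like N-Boc lactam carbonyl (the ester is less electrophilic at −78 °C) followed by acid-catalysed N,O-acetal formation is the standard entry to an N-acyliminium precursor, and C3 is untouched.

Step 2
Reactants: 3 methyl (2S)-1-Boc-5-methoxypyrrolidine-2-carboxylate
Product: 4 tert-butyl (2S)-2-(hydroxymethyl)-5-methoxypyrrolidine-1-carboxylate
Conditions: LiBH4, THF, 0 °C to rt
Reagents that add atoms: none
Why: Borohydride ester reduction leaves the carbamate and N,O-acetal alone and turns the amino-acid carboxyl carbon into C18H2–OH without touching C3.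

Step 3
Reactants: 4 tert-butyl (2S)-2-(hydroxymethyl)-5-methoxypyrrolidine-1-carboxylate; 5 3-bromo-2-methylprop-1-ene
Product: 6 tert-butyl (2S)-5-methoxy-2-[(2-methylprop-2-enyloxy)methyl]pyrrolidine-1-carboxylate
Conditions: NaH, Bu4NI (cat.), THF/DMF, 0 °C to rt
Reagents that add atoms: none
Why: Williamson etherification of the primary alkoxide with an allylic bromide is fast enough at 0 °C to outrun attack on the Boc group, and the N,O-acetal is base-stable.

Step 4
Reactants: 6 tert-butyl (2S)-5-methoxy-2-[(2-methylprop-2-enyloxy)methyl]pyrrolidine-1-carboxylate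
Product: 7 tert-butyl (2S)-5-methoxy-2-[(2-oxopropoxy)methyl]pyrrolidine-1-carboxylate
Conditions: O3, CH2Cl2, −78 °C; Me2S
Reagents that add atoms: ozone ([O-][O+]=O)
Why: Ozonolysis of the 1,1-disubstituted alkene with reductive work-up unmasks the methyl ketone C20=O, since the alkene is far more reactive towards ozone than the ether and acetal C–H bonds.

Step 5
Reactants: 7 tert-butyl (2S)-5-methoxy-2-[(2-oxopropoxy)methyl]pyrrolidine-1-carboxylate
Product: 10 tert-butyl (2S)-5-methoxy-2-[(2S)-4-methyl-2,5-dihydrofuran-2-yl]pyrrolidine-1-carboxylate, via diazoalkene 8 (not isolated), via alkylidene carbene 9 (not isolated)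
Conditions: TMSCHN2, n-BuLi, THF, −78 °C; add 7; −78 °C to 0 °C
Reagents that add atoms: trimethylsilyldiazomethane (C[Si](C)(C)C=[N+]=[N-])
Why: Lithiated TMS-diazomethane adds to C20=O of 7, Peterson-type loss of Me3SiOLi gives diazoalkene 8, and loss of N2 gives the free alkylidene carbene 9 with the divalent carbon C19 on C20. The closest known reaction type is the alkylidene-carbene 1,5-C–H insertion of α-alkoxy ketones to 3-substituted 2,5-dihydrofurans (Colvin/Seyferth–Gilbert-type carbene generation). The singlet carbene inserts in one concerted step, with retention at carbon, into a C18–H bond, so the new C19–C18 bond closes the five-membered ring O/C21/C20/C19/C18 through a 1,5 cyclic transition state and avoids the disfavoured 5-endo-trig closure that a C18 radical or anion would need. Site selectivity is built into the substrate: C18H2 is the only carbon 1,5 to C19 and its C–H bonds are made hydridic by the ring-oxygen lone pair, while the methyl branch has no 1,5 C–H, 1,2-alkyl shift to an alkyne is slow for dialkyl carbenes, and 1,6-insertion at C3–H is kinetically uncompetitive. The new centre C18 is controlled by C3: in the rotamer with C18–O anti to C3–C2 (small oxygen next to Boc, forming ring over C3–H) only the pro-S hydrogen, which points away from the carbamate, can be reached, and this should give 18S. The carbamate, the N,O-acetal and C3 are inert to the reagent at these temperatures.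

Step 6
Reactants: 11 tert-butyl 4-oxobutanoate; 12 methyl prop-2-ynoate
Product: 13 7-tert-butyl 1-methyl (4R)-4-hydroxyhept-2-ynedioate
Conditions: 12, Et2Zn, (S)-BINOL (40 mol %), HMPA, CH2Cl2, rt; Ti(OiPr)4; then 11, rt
Reagents that add atoms: none
Why: Catalytic asymmetric alkynylzinc addition (BINOL–Ti) forms C10–C11 and sets C11 by ligand-directed Si-face delivery, while the tert-butyl ester is inert.

Step 7
Reactants: 13 7-tert-butyl 1-methyl (4R)-4-hydroxyhept-2-ynedioate
Product: 15 tert-butyl 3-[(2R)-5-oxo-2,5-dihydrofuran-2-yl]propanoate, via Z-hydroxy enoate 14 (not isolated)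
Conditions: H2 (1 atm), Lindlar catalyst, quinoline, EtOAc, rt
Reagents that add atoms: none
Why: Lindlar semihydrogenation gives the Z-enoate, whose C11 hydroxyl lies next to the methyl ester and lactonises spontaneously to the butenolide, while the hindered tert-butyl ester does not compete and C11 is untouched.

Step 8
Reactants: 15 tert-butyl 3-[(2R)-5-oxo-2,5-dihydrofuran-2-yl]propanoate
Product: 16 tert-butyl 3-[(2R,3S)-3-ethyl-5-(trimethylsilyloxy)-2,3-dihydrofuran-2-yl]propanoate (used crude)
Conditions: EtMgBr, CuBr·SMe2 (cat.), TMSCl, DMPU, THF, −78 °C; pentane, cold NaHCO3 wash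
Reagents that add atoms: ethylmagnesium bromide (CC[Mg]Br); chlorotrimethylsilane (C[Si](C)(C)Cl)
Why: Copper-catalysed, TMSCl-accelerated conjugate addition delivers ethyl to C10 anti to the C11 side chain (trans-4,5) and traps the enolate regiospecifically as the ketene silyl acetal.

Step 9
Reactants: 10 tert-butyl (2S)-5-methoxy-2-[(2S)-4-methyl-2,5-dihydrofuran-2-yl]pyrrolidine-1-carboxylate; 16 tert-butyl 3-[(2R,3S)-3-ethyl-5-(trimethylsilyloxy)-2,3-dihydrofuran-2-yl]propanoate
Product: 18 tert-butyl (2S,5S)-5-[(3R,4S,5R)-5-(3-tert-butoxy-3-oxopropyl)-4-ethyl-2-oxooxolan-3-yl]-2-[(2S)-4-methyl-2,5-dihydrofuran-2-yl]pyrrolidine-1-carboxylate, via N-acyliminium ion 17 (not isolated)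
Conditions: TMSOTf (10–20 mol %), CH2Cl2, −78 °C
Reagents that add atoms: none
Why: In this Mukaiyama–Mannich reaction the ion 17 is attacked at C9a anti to the C3 substituent (held pseudoaxial by A1,3 strain with Boc, giving 2,5-trans) by the face of 16 anti to the C10 ethyl group, so each partner's own ring fixes its new centre (9aS, 9R).

Step 10
Reactants: 18 the Mannich lactone
Product: 19 the corresponding lactol (2-hydroxyoxolane, anomer mixture; all other centres as in 18)
Conditions: DIBAL-H (1.2 equiv), CH2Cl2, −78 °C; Rochelle salt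
Reagents that add atoms: none
Why: Low-temperature DIBAL-H reduction stops at the lactol because the aluminate is stable at −78 °C, and the lactone is more electrophilic than the tert-butyl ester or the carbamate.

Step 11
Reactants: 19 the lactol; 20 [2-(1,3-dioxolan-2-yl)ethyl]triphenylphosphonium bromide
Product: 22 N-Boc (3S,9aS)-pyrrolidine with the (18S)-4-methyl-2,5-dihydrofuran-2-yl group at C3 and at C9a the (9R)-CH[(Z)-CH=CH–CH2–(1,3-dioxolan-2-yl)]–(10S)-CH(Et)–[(11R)-5-oxooxolan-2-yl] chain, via hydroxy ester 21 (not isolated)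
Conditions: 20 (3 equiv), KHMDS, THF, 0 °C; add 19 at −78 °C; warm to rt
Reagents that add atoms: none
Why: Wittig olefination of the open hydroxy-aldehyde form of the lactol with the non-stabilised ylide attaches C7–C5, and the liberated C11 potassium alkoxide closes onto the tert-butyl ester (5-exo-trig acyl substitution), so O11 passes from the temporary lactone to ring B without disturbing C9–C11.

Step 12
Reactants: 22 the ring-B lactone
Product: 23 the (13S)-13-methyl derivative of 22 (methyl trans to the C11 substituent)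
Conditions: LDA (1.1 equiv), THF, −78 °C; MeI
Reagents that add atoms: iodomethane (CI)
Why: In this kinetic lactone-enolate alkylation methyl iodide approaches anti to the bulky C11 substituent and gives the trans-3,5 lactone, and no other acidic site is present.

Step 13
Reactants: 23 the methylated lactone
Product: 24 the butenolide in which ring A is (18S)-4-methyl-5-oxo-2,5-dihydrofuran-2-yl (otherwise as 23)
Conditions: CrO3, 3,5-dimethylpyrazole, CH2Cl2, −20 °C
Reagents that add atoms: chromium trioxide (O=[Cr](=O)=O)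
Why: Chromium(VI)–dimethylpyrazole allylic oxidation should take C21H2, the only methylene that is both allylic and α to oxygen, to the carbonyl, because the tertiary, crowded C18–H and the plain allylic positions of C7=C8 are slower.

Step 14
Reactants: 24 the butenolide
Product: 25 the saturated N-Boc bis-lactone acetal (3S,9R,9aS,10S,11R,13S,18S,20S) with a C8–C7–C6–C5(dioxolane) chain
Conditions: H2 (1–4 atm), 5 % Rh/Al2O3, EtOAc, rt
Reagents that add atoms: none
Why: Heterogeneous hydrogenation adds H2 to the butenolide face anti to the C18 pyrrolidinyl group, which places the C20 methyl cis to it (20S), and it saturates C7=C8 in the same operation, with rhodium avoiding hydrogenolysis of the allylic C18–O bond.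

Step 15
Reactants: 25 the saturated N-Boc bis-lactone acetal
Product: 28 the target CNP0135535.1, via amino aldehyde 26 (not isolated), via cyclic iminium ion 27 (not isolated)
Conditions: TFA/CH2Cl2/H2O, rt; evaporate; NaBH(OAc)3, ClCH2CH2Cl, rt
Reagents that add atoms: none
Why: Acid removes Boc and the dioxolane, the amino aldehyde condenses to the seven-membered iminium ion, and triacetoxyborohydride reduces it (intramolecular reductive amination) without touching the lactones or creating a stereocentre.

**Compound list**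
1 | methyl (2S)-1-Boc-5-oxopyrrolidine-2-carboxylate | COC(=O)[C@@H]1CCC(=O)N1C(=O)OC(C)(C)C | starting material
2 | methyl (2S)-1-Boc-5-hydroxypyrrolidine-2-carboxylate (C5 epimers) | COC(=O)[C@@H]1CCC(O)N1C(=O)OC(C)(C)C | intermediate
3 | methyl (2S)-1-Boc-5-methoxypyrrolidine-2-carboxylate (C5 epimers) | COC(=O)[C@@H]1CCC(OC)N1C(=O)OC(C)(C)C | intermediate
4 | tert-butyl (2S)-2-(hydroxymethyl)-5-methoxypyrrolidine-1-carboxylate | OC[C@@H]1CCC(OC)N1C(=O)OC(C)(C)C | intermediate
5 | 3-bromo-2-methylprop-1-ene | C=C(C)CBr | starting material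
6 | tert-butyl (2S)-5-methoxy-2-[(2-methylprop-2-enyloxy)methyl]pyrrolidine-1-carboxylate | C=C(C)COC[C@@H]1CCC(OC)N1C(=O)OC(C)(C)C | intermediate
7 | tert-butyl (2S)-5-methoxy-2-[(2-oxopropoxy)methyl]pyrrolidine-1-carboxylate | CC(=O)COC[C@@H]1CCC(OC)N1C(=O)OC(C)(C)C | intermediate
8 | tert-butyl (2S)-2-[(3-diazo-2-methylprop-2-enyloxy)methyl]-5-methoxypyrrolidine-1-carboxylate | [N-]=[N+]=C=C(C)COC[C@@H]1CCC(OC)N1C(=O)OC(C)(C)C | intermediate
9 | alkylidene carbene derived from 8 (divalent C19 on C20) | [C]=C(C)COC[C@@H]1CCC(OC)N1C(=O)OC(C)(C)C | intermediate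
10 | tert-butyl (2S)-5-methoxy-2-[(2S)-4-methyl-2,5-dihydrofuran-2-yl]pyrrolidine-1-carboxylate | CC1=C[C@H](OC1)[C@@H]2CCC(OC)N2C(=O)OC(C)(C)C | intermediate
11 | tert-butyl 4-oxobutanoate | CC(C)(C)OC(=O)CCC=O | starting material
12 | methyl prop-2-ynoate | C#CC(=O)OC | starting material
13 | 7-tert-butyl 1-methyl (4R)-4-hydroxyhept-2-ynedioate | COC(=O)C#C[C@H](O)CCC(=O)OC(C)(C)C | intermediate
14 | 7-tert-butyl 1-methyl (2Z,4R)-4-hydroxyhept-2-enedioate | COC(=O)/C=C\[C@H](O)CCC(=O)OC(C)(C)C | intermediate
15 | tert-butyl 3-[(2R)-5-oxo-2,5-dihydrofuran-2-yl]propanoate | O=C1C=C[C@@H](CCC(=O)OC(C)(C)C)O1 | intermediate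
16 | tert-butyl 3-[(2R,3S)-3-ethyl-5-(trimethylsilyloxy)-2,3-dihydrofuran-2-yl]propanoate | CC[C@H]1C=C(O[Si](C)(C)C)O[C@@H]1CCC(=O)OC(C)(C)C | intermediate
17 | (2S)-1-Boc-2-[(2S)-4-methyl-2,5-dihydrofuran-2-yl]-3,4-dihydro-2H-pyrrolium | CC1=C[C@H](OC1)[C@@H]2CCC=[N+]2C(=O)OC(C)(C)C | intermediate
18 | tert-butyl (2S,5S)-5-[(3R,4S,5R)-5-(3-tert-butoxy-3-oxopropyl)-4-ethyl-2-oxooxolan-3-yl]-2-[(2S)-4-methyl-2,5-dihydrofuran-2-yl]pyrrolidine-1-carboxylate | CC[C@@H]1[C@@H](CCC(=O)OC(C)(C)C)OC(=O)[C@H]1[C@@H]2CC[C@H](N2C(=O)OC(C)(C)C)[C@@H]3C=C(C)CO3 | intermediate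
19 | lactol of 18 (anomers) | CC[C@@H]1[C@@H](CCC(=O)OC(C)(C)C)OC(O)[C@H]1[C@@H]2CC[C@H](N2C(=O)OC(C)(C)C)[C@@H]3C=C(C)CO3 | intermediate
20 | [2-(1,3-dioxolan-2-yl)ethyl]triphenylphosphonium bromide | [Br-].C1COC(O1)CC[P+](c2ccccc2)(c2ccccc2)c2ccccc2 | starting material
21 | (11R)-hydroxy tert-butyl ester with the Z-C7=C8 alkene | CC[C@@H]([C@@H](/C=C\CC1OCCO1)[C@@H]2CC[C@H](N2C(=O)OC(C)(C)C)[C@@H]3C=C(C)CO3)[C@H](O)CCC(=O)OC(C)(C)C | intermediate
22 | ring-B lactone (13-unsubstituted), Z-alkene, dihydrofuran | CC[C@@H]([C@@H](/C=C\CC1OCCO1)[C@@H]2CC[C@H](N2C(=O)OC(C)(C)C)[C@@H]3C=C(C)CO3)[C@H]4CCC(=O)O4 | intermediate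
23 | (13S)-methyl lactone B, Z-alkene, dihydrofuran | CC[C@@H]([C@@H](/C=C\CC1OCCO1)[C@@H]2CC[C@H](N2C(=O)OC(C)(C)C)[C@@H]3C=C(C)CO3)[C@H]4C[C@H](C)C(=O)O4 | intermediate
24 | ring-A butenolide | CC[C@@H]([C@@H](/C=C\CC1OCCO1)[C@@H]2CC[C@H](N2C(=O)OC(C)(C)C)[C@@H]3C=C(C)C(=O)O3)[C@H]4C[C@H](C)C(=O)O4 | intermediate
25 | saturated N-Boc bis-lactone acetal | CC[C@@H]([C@@H](CCCC1OCCO1)[C@@H]2CC[C@H](N2C(=O)OC(C)(C)C)[C@@H]3C[C@H](C)C(=O)O3)[C@H]4C[C@H](C)C(=O)O4 | intermediate
26 | amino aldehyde | CC[C@@H]([C@@H](CCCC=O)[C@@H]2CC[C@H](N2)[C@@H]3C[C@H](C)C(=O)O3)[C@H]4C[C@H](C)C(=O)O4 | intermediate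
27 | bicyclic iminium ion (N4=C5) | CC[C@@H]([C@H]1CCCC=[N+]2[C@H]1CC[C@H]2[C@@H]1C[C@H](C)C(=O)O1)[C@H]1C[C@H](C)C(=O)O1 | intermediate
28 | CNP0135535.1 (3S,9R,9aS,10S,11R,13S,18S,20S) | CC[C@@H]([C@H]1CCCCN2[C@H]1CC[C@H]2[C@@H]1C[C@H](C)C(=O)O1)[C@H]1C[C@H](C)C(=O)O1 | target

Total step count: 15. Longest linear sequence: 12 (steps 1–5 and 9–15).

**Steps most likely to fail**

Step 5. The carbene may not discriminate well between the two diastereotopic C18–H bonds, or it may be diverted before insertion. The fallback sets out from 4 and returns at 10. It makes the C18 centre first and closes the ring at C19=C20 instead.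
- Alcohol 4 is oxidised (SO3·pyridine, DMSO, Et3N) to the aldehyde tert-butyl (2S)-2-formyl-5-methoxypyrrolidine-1-carboxylate F1.
- Vinylmagnesium bromide is added to give the allylic alcohol tert-butyl (2S)-2-[(1S)-1-hydroxyprop-2-enyl]-5-methoxypyrrolidine-1-carboxylate F2. Any C18 epimer is separated and corrected by Mitsunobu inversion.
- NaH and 5 give the diene tert-butyl (2S)-5-methoxy-2-[(1S)-1-(2-methylprop-2-enyloxy)prop-2-enyl]pyrrolidine-1-carboxylate F3.
- Ruthenium-catalysed ring-closing metathesis of F3 gives 10.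

Step 9. Two hindered partners may couple sluggishly, facial selectivity at C9a may erode, or the ketene silyl acetal may be lost by hydrolysis. The fallback sets out from 10 and 15 and returns at 18. It reverses the order of the two C–C bond formations on the butenolide.
- A sulfide/TMSOTf-mediated Morita–Baylis–Hillman-type coupling of the iminium ion from 10 with the unhindered butenolide 15, followed by DBU elimination, gives the α-substituted butenolide tert-butyl (2S,5S)-5-[(5R)-5-(3-tert-butoxy-3-oxopropyl)-2-oxo-2,5-dihydrofuran-3-yl]-2-[(2S)-4-methyl-2,5-dihydrofuran-2-yl]pyrrolidine-1-carboxylate F4.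
- Copper-catalysed addition of EtMgBr anti to the C11 chain, then protonation and base equilibration of C9 to the all-trans lactone, gives 18.

Step 13. Oxidation may compete at C18–H (with aromatisation to a furan) or at the allylic positions of the C7=C8 alkene. The fallback sets out from 23 and returns at 25. It removes the competing alkene before any oxidation.
- Diimide (2-nitrobenzenesulfonyl hydrazide, Et3N) saturates only the disubstituted alkene and gives the saturated-chain dihydrofuran F5.
- Allylic oxidation then has a single alkene to address and gives the saturated-chain butenolide F6.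
- Hydrogenation of F6 over rhodium gives 25.

**Further compounds**
F1 | step 5 | tert-butyl (2S)-2-formyl-5-methoxypyrrolidine-1-carboxylate | O=C[C@@H]1CCC(OC)N1C(=O)OC(C)(C)C
F2 | step 5 | tert-butyl (2S)-2-[(1S)-1-hydroxyprop-2-enyl]-5-methoxypyrrolidine-1-carboxylate | C=C[C@H](O)[C@@H]1CCC(OC)N1C(=O)OC(C)(C)C
F3 | step 5 | tert-butyl (2S)-5-methoxy-2-[(1S)-1-(2-methylprop-2-enyloxy)prop-2-enyl]pyrrolidine-1-carboxylate | C=C[C@H](OCC(C)=C)[C@@H]1CCC(OC)N1C(=O)OC(C)(C)C
F4 | step 9 | tert-butyl (2S,5S)-5-[(5R)-5-(3-tert-butoxy-3-oxopropyl)-2-oxo-2,5-dihydrofuran-3-yl]-2-[(2S)-4-methyl-2,5-dihydrofuran-2-yl]pyrrolidine-1-carboxylate | CC(C)(C)OC(=O)CC[C@@H]1C=C(C(=O)O1)[C@@H]2CC[C@H](N2C(=O)OC(C)(C)C)[C@@H]3C=C(C)CO3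
F5 | step 13 | saturated-chain dihydrofuran (23 with C7–C8 single bond) | CC[C@@H]([C@@H](CCCC1OCCO1)[C@@H]2CC[C@H](N2C(=O)OC(C)(C)C)[C@@H]3C=C(C)CO3)[C@H]4C[C@H](C)C(=O)O4
F6 | step 13 | saturated-chain butenolide (24 with C7–C8 single bond) | CC[C@@H]([C@@H](CCCC1OCCO1)[C@@H]2CC[C@H](N2C(=O)OC(C)(C)C)[C@@H]3C=C(C)C(=O)O3)[C@H]4C[C@H](C)C(=O)O4
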